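**Plan**
- Number the quinone ring of the target C1 and C4 (carbonyls), C2 (acetoxy-bearing), C3 and C6 (aryl-bearing), C5 (C–H). The phenols are unmasked last, the acetate comes from acetylation of a hydroxyquinone, and the C2 oxygen is traced back to a C–H bond, which leaves the C2-symmetric 2,5-diaryl-1,4-benzoquinone 5.
- In 5 the ring bonds C1–C2 and C4–C5 (each from a carbonyl carbon to the neighbouring unsubstituted sp2 carbon) are cut together. The ring consists of two identical C(=O)–C(Ar)=CH units joined head to tail (carbonyls para, aryl-bearing carbons para), so it is the cyclodimer of arylcyclopropenone 4.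
- Forward: alkyne 1 plus difluorocarbene gives the three-membered ring of 4; a zerovalent-nickel [3+3] cyclodimerisation then builds the whole six-membered quinone ring, at the quinone oxidation level, in one operation.
- One of the two equivalent ring C–H positions is then oxygenated (epoxidation, acid isomerisation), the acidic hydroxyl is acetylated, and the benzyl ethers are removed by hydrogenolysis with aerobic re-oxidation.
- Stereochemistry: the target has no stereocentre; the only stereogenic intermediate, racemic epoxide 6, is converted into achiral 7.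

Key step: step 2

Remark: 1-(benzyloxy)-4-ethynylbenzene is taken as a catalogue compound; compounds that put carbon atoms into the target are numbered as starting materials.

Step 1
Reactants: 1 1-(benzyloxy)-4-ethynylbenzene; 2 (trifluoromethyl)trimethylsilane
Product: 4 2-[4-(benzyloxy)phenyl]cycloprop-2-en-1-one, via gem-difluorocyclopropene 3 (not isolated)
Conditions: TMSCF3, NaI, THF, 65–110 °C (sealed tube); then H2O, SiO2, rt
Reagents that add atoms: (trifluoromethyl)trimethylsilane, C[Si](C)(C)C(F)(F)F (its CF2 carbon becomes the carbonyl carbon); water, O (carbonyl oxygen)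
Why: Iodide-initiated release of difluorocarbene from TMSCF3 and its [2+1] cycloaddition to the terminal alkyne should give the gem-difluorocyclopropene, whose C–F bonds ionise readily (cyclopropenylium character) so that water turns CF2 into C=O, the established route from terminal alkynes to monosubstituted cyclopropenones.

Step 2
Reactants: 4 2-[4-(benzyloxy)phenyl]cycloprop-2-en-1-one (two molecules)
Product: 5 2,5-bis[4-(benzyloxy)phenyl]-1,4-benzoquinone
Conditions: Ni(COD)2 (10 mol %), PhMe, rt
Reagents that add atoms: none
Why: Zerovalent nickel should insert into the strained, unhindered acyl–C(H) σ-bond of 4 to give a nickelacyclobutenone; a second molecule of 4 enters through the same bond so that its C–H carbon becomes bonded to the first acyl carbon, and C(sp2)–C(acyl) reductive elimination from the resulting seven-membered nickelacycle forms the second acyl–CH bond and returns zerovalent nickel. The closest known reaction type is the Ni(COD)2-catalysed cyclodimerisation of diarylcyclopropenones to tetraaryl-1,4-benzoquinones, a strain-driven C–C activation. The six-membered ring closes by a formal [3+3] head-to-tail union of two C(=O)–C(Ar)=CH units, the last bond being made by reductive elimination at nickel and not by a pericyclic closure. No stereocentre is formed. The step needs head-to-tail (not head-to-head) union and cleavage of the same ring bond in both units; the steric difference between the C–H carbon and the aryl-bearing carbon of 4 should direct nickel to the acyl–CH bond each time, uniform cleavage can only lead to the 2,5-diaryl quinone, and the absence of CO together with the low temperature should disfavour decarbonylation to the alkyne.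

Step 3
Reactants: 5 2,5-bis[4-(benzyloxy)phenyl]-1,4-benzoquinone
Product: 7 2,5-bis[4-(benzyloxy)phenyl]-3-hydroxy-1,4-benzoquinone, via quinone monoepoxide 6 (not isolated)
Conditions: tBuOOH (1.05 equiv), benzyltrimethylammonium hydroxide (cat.), THF, 0 °C; then TsOH·H2O (cat.), CH2Cl2, rt
Reagents that add atoms: tert-butyl hydroperoxide, CC(C)(C)OO
Why: Weitz–Scheffer nucleophilic epoxidation of one of the two equivalent electron-poor C=C bonds (hydroperoxide adds to the C–H carbon, the aryl-stabilised enolate closes the oxirane) should be followed by acid opening at the aryl-bearing carbon (cation stabilised by the para-benzyloxyphenyl group) and loss of the adjacent proton, the known epoxyquinone-to-hydroxyquinone isomerisation, which also removes the two stereocentres of racemic 6.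

Step 4
Reactants: 7 2,5-bis[4-(benzyloxy)phenyl]-3-hydroxy-1,4-benzoquinone; 8 acetic anhydride
Product: 9 2,5-bis[4-(benzyloxy)phenyl]-3,6-dioxocyclohexa-1,4-dien-1-yl acetate
Conditions: Ac2O, pyridine, CH2Cl2, 0 °C
Reagents that add atoms: acetic anhydride, CC(=O)OC(C)=O
Why: O-acetylation of the acidic hydroxyquinone (a vinylogous carboxylic acid) is a standard esterification, and it is the only free hydroxyl in 7 because both phenols are masked as benzyl ethers.

Step 5
Reactants: 9 2,5-bis[4-(benzyloxy)phenyl]-3,6-dioxocyclohexa-1,4-dien-1-yl acetate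
Product: 11 neonambiquinone A, via hydroquinone monoacetate 10 (not isolated)
Conditions: H2 (1 atm), Pd/C, EtOAc, rt; then N2 purge, air, rt
Reagents that add atoms: none
Why: Hydrogenolysis of the two benzyl aryl ethers over Pd/C (the quinone is reduced to the hydroquinone in passing) followed by Pd/C-mediated aerobic dehydrogenation of the hydroquinone should restore the quinone under neutral, non-nucleophilic conditions that leave the labile enol acetate in place.

**Compound list**
1 | 1-(benzyloxy)-4-ethynylbenzene | C#Cc1ccc(OCc2ccccc2)cc1 | starting material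
2 | (trifluoromethyl)trimethylsilane | C[Si](C)(C)C(F)(F)F | starting material
3 | 1-[4-(benzyloxy)phenyl]-3,3-difluorocycloprop-1-ene | FC1(F)C=C1c1ccc(OCc2ccccc2)cc1 | intermediate (not isolated)
4 | 2-[4-(benzyloxy)phenyl]cycloprop-2-en-1-one | O=C1C=C1c1ccc(OCc2ccccc2)cc1 | intermediate
5 | 2,5-bis[4-(benzyloxy)phenyl]cyclohexa-2,5-diene-1,4-dione | O=C1C=C(c2ccc(OCc3ccccc3)cc2)C(=O)C=C1c1ccc(OCc2ccccc2)cc1 | intermediate
6 | 1,4-bis[4-(benzyloxy)phenyl]-7-oxabicyclo[4.1.0]hept-3-ene-2,5-dione (racemic; cis ring fusion is the only possible one) | O=C1C=C(c2ccc(OCc3ccccc3)cc2)C(=O)C2OC12c1ccc(OCc2ccccc2)cc1 | intermediate (not isolated)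
7 | 2,5-bis[4-(benzyloxy)phenyl]-3-hydroxycyclohexa-2,5-diene-1,4-dione | O=C1C=C(c2ccc(OCc3ccccc3)cc2)C(=O)C(O)=C1c1ccc(OCc2ccccc2)cc1 | intermediate
8 | acetic anhydride | CC(=O)OC(C)=O | starting material
9 | 2,5-bis[4-(benzyloxy)phenyl]-3,6-dioxocyclohexa-1,4-dien-1-yl acetate | CC(=O)OC1=C(c2ccc(OCc3ccccc3)cc2)C(=O)C=C(c2ccc(OCc3ccccc3)cc2)C1=O | intermediate
10 | 3,6-dihydroxy-2,5-bis(4-hydroxyphenyl)phenyl acetate | CC(=O)Oc1c(-c2ccc(O)cc2)c(O)cc(-c2ccc(O)cc2)c1O | intermediate (not isolated)
11 | neonambiquinone A, 2,5-bis(4-hydroxyphenyl)-3,6-dioxocyclohexa-1,4-dien-1-yl acetate | CC(=O)OC1=C(c2ccc(O)cc2)C(=O)C=C(c2ccc(O)cc2)C1=O | target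

Total step count: 5. Longest linear sequence: 5 steps.

**Steps most likely to fail**

1. Step 2. The two cyclopropenone units may open at different ring bonds or join head to head, and decarbonylation to the alkyne with subsequent oligomerisation may compete, so that the 2,5-diaryl quinone is not formed cleanly. The fallback sets out from 1, forms the same two ring bonds by ionic condensation, and comes back at 5. Oxidative bis(methoxycarbonylation) of 1 (PdI2/KI cat., CO/air, MeOH) should give dimethyl (Z)-2-[4-(benzyloxy)phenyl]but-2-enedioate F1. Conjugate reduction (Mg, MeOH) should give dimethyl 2-[4-(benzyloxy)phenyl]butanedioate F2. A succinylsuccinate-type Claisen–Dieckmann cyclodimerisation (NaOMe, PhMe/MeOH, reflux) should give dimethyl 2,5-bis[4-(benzyloxy)phenyl]-3,6-dioxocyclohexane-1,4-dicarboxylate F3, the product being the only one that can rest as a stabilised bis-enolate. Krapcho dealkoxycarbonylation (LiCl, wet DMSO, 150 °C) should give 2,5-bis[4-(benzyloxy)phenyl]cyclohexane-1,4-dione F4, and dehydrogenation with DDQ (dioxane, reflux) should return 5.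

2. Step 3. A second epoxidation of the remaining enedione C=C, or ring contraction by acyl shift during the acid opening, may erode the mono-oxygenation. The fallback sets out from 5 and comes back at 7. Thiele–Winter acetoxylation (Ac2O, BF3·OEt2, rt) is self-limiting because the product is aromatic, and should give 3,6-bis[4-(benzyloxy)phenyl]benzene-1,2,4-triyl triacetate F5. Methanolysis under air (K2CO3, MeOH, air; then dilute acid) should give the triol, which oxidises to 7.

3. Step 5. Migration of the acetyl group to the neighbouring hydroxyl at the hydroquinone stage, loss of the labile enol acetate, or incomplete re-oxidation may occur. The fallback sets out from 7 and comes back at 11, and it avoids the hydroquinone acetate altogether. Hydrogenolysis of 7 (H2, Pd/C, EtOAc/MeOH; then air) should give 3-hydroxy-2,5-bis(4-hydroxyphenyl)cyclohexa-2,5-diene-1,4-dione F6. Only its quinone hydroxyl is acidic enough to be ionised by one equivalent of mild base, so it should be acetylated selectively (Ac2O 1.0 equiv, Et3N 1.0 equiv, THF, −20 °C) to give 11.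

**Further compounds**
F1 | step 2 | dimethyl (Z)-2-[4-(benzyloxy)phenyl]but-2-enedioate | COC(=O)/C=C(/c1ccc(OCc2ccccc2)cc1)C(=O)OC
F2 | step 2 | dimethyl 2-[4-(benzyloxy)phenyl]butanedioate (racemic) | COC(=O)CC(C(=O)OC)c1ccc(OCc2ccccc2)cc1
F3 | step 2 | dimethyl 2,5-bis[4-(benzyloxy)phenyl]-3,6-dioxocyclohexane-1,4-dicarboxylate (mixture of stereoisomers and enol forms) | COC(=O)C1C(c2ccc(OCc3ccccc3)cc2)C(=O)C(C(=O)OC)C(c2ccc(OCc3ccccc3)cc2)C1=O
F4 | step 2 | 2,5-bis[4-(benzyloxy)phenyl]cyclohexane-1,4-dione (mixture of stereoisomers) | O=C1CC(c2ccc(OCc3ccccc3)cc2)C(=O)CC1c1ccc(OCc2ccccc2)cc1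
F5 | step 3 | 3,6-bis[4-(benzyloxy)phenyl]benzene-1,2,4-triyl triacetate | CC(=O)Oc1c(OC(C)=O)c(-c2ccc(OCc3ccccc3)cc2)c(OC(C)=O)cc1-c1ccc(OCc2ccccc2)cc1
F6 | step 5 | 3-hydroxy-2,5-bis(4-hydroxyphenyl)cyclohexa-2,5-diene-1,4-dione | O=C1C=C(c2ccc(O)cc2)C(=O)C(O)=C1c1ccc(O)cc1
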